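**Retrosynthetic overview**
1. The dihydropyran ring is formed last. An ortho-quinone methide (from benzaldehyde and 2,4-diformylphloroglucinol) undergoes an oxa-[4+2] addition to the exocyclic C4=C15 bond of a muurola-4(15),5-diene. This sets the spiro carbon and the benzylic carbon.
2. The diene comes from the C15-nor enone by methylenation. The enone comes from a cis-fused nor-muurolenone by alkene saturation and regioselective desaturation.
3. Ring A closes at C6–C7 as in the bisabolane → bicyclic cadinane-type cyclisation. It is run as a Lewis-acid conjugate ene reaction of a 4-alkylcyclohexenone, and this sets C7.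
4. Ring B comes from an organocatalytic Michael/aldol annulation of (R)-citronellal with methyl vinyl ketone. C10 comes from the chiral pool and C1 from the catalyst.
5. Order of ring formation: ring B, then ring A, then the dihydropyran.

Assumption: cadinane numbering is used for the terpene carbons (C1 ring-fusion CH, C4 spiro carbon, C5=C6 alkene, C7 CH-iPr, C10 CH-CH3, C15 chroman CH2), and commercial (R)-citronellal of at least 97 % ee is used.

**Step 1**
Reactants: 1 (R)-citronellal; 2 methyl vinyl ketone
Product: 4 (4R)-4-[(2R)-6-methylhept-5-en-2-yl]cyclohex-2-en-1-one, via keto-aldehyde 3 (not isolated)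
Conditions: (R)-2-(methoxydiphenylmethyl)pyrrolidine (5 mol %), ethyl 3,4-dihydroxybenzoate (20 mol %), neat, 4 °C; then 0.1 M aq KOH (cat.), nBu4NOH (cat.), THF–Et2O, reflux, same flask
Reagents that add atoms: methyl vinyl ketone, C=CC(C)=O
Why: This is an enamine-catalysed asymmetric Michael addition followed by intramolecular aldol condensation (organocatalytic Robinson-type annulation), in which C10 is carried over from 1 and the new C1 centre (2R in 3) is set by the catalyst, whose CPh2OMe group blocks one face of the E-enamine and so gives the C1-H/C10-H syn relationship that substrate-controlled enolate alkylation of menthone-type ketones does not give.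

**Step 2**
Reactants: 4 (4R)-4-[(2R)-6-methylhept-5-en-2-yl]cyclohex-2-en-1-one
Product: 5 (4aR,5R,8R,8aR)-5-methyl-8-(prop-1-en-2-yl)octahydronaphthalen-2(1H)-one
Conditions: Me2AlCl (1.1 equiv), CH2Cl2, −78 °C to 0 °C; aq HCl quench
Reagents that add atoms: none
Why: In this Lewis-acid-promoted intramolecular conjugate ene (cation–olefin) reaction, modelled on the bisabolyl-to-bicyclic closure, the tether forces axial attack on C6 anti to the pseudo-axial H1 (cis fusion) through a chair in which C10-CH3 and the developing isopropenyl group are equatorial, so H7 ends trans to H1, while the mild proton-scavenging Lewis acid keeps the 1,5-hydrogen transfer ahead of the 1,2-hydride shifts that would invert C7.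

**Step 3**
Reactants: 5 (4aR,5R,8R,8aR)-5-methyl-8-(prop-1-en-2-yl)octahydronaphthalen-2(1H)-one
Product: 6 (4aR,5R,8S,8aS)-5-methyl-8-(propan-2-yl)octahydronaphthalen-2(1H)-one
Conditions: H2 (1 atm), RhCl(PPh3)3 (5 mol %), toluene–EtOH, rt
Reagents that add atoms: none
Why: Homogeneous hydrogenation saturates only the unhindered 1,1-disubstituted alkene, leaves the ketone alone and does not move the double bond into C7, so no stereocentre changes (the descriptors at C7 and C6 change only through substituent priorities).

**Step 4**
Reactants: 6 (4aR,5R,8S,8aS)-5-methyl-8-(propan-2-yl)octahydronaphthalen-2(1H)-one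
Product: 8 (4aR,5R,8S)-5-methyl-8-(propan-2-yl)-4,4a,5,6,7,8-hexahydronaphthalen-2(3H)-one, via silyl enol ether 7 (not isolated)
Conditions: Me3SiOTf, Et3N, CH2Cl2, rt, 12 h (equilibrating); volatiles removed; Pd(OAc)2 (10 mol %), O2 (1 atm), DMSO, rt
Reagents that add atoms: none
Why: In this Saegusa–Ito oxidation, equilibrating soft enolisation of the cis-fused 2-decalone should favour the C4=C5 silyl enol ether (the usual sense for cis-fused systems, helped by relief of the gauche C5H2/isopropyl contact), and the divalent palladium enolate then loses H6 by syn β-hydride elimination at room temperature, which erases C6 and leaves the γ-centres C1 and C7 unepimerised.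

**Step 5**
Reactants: 8 (4aR,5R,8S)-5-methyl-8-(propan-2-yl)-4,4a,5,6,7,8-hexahydronaphthalen-2(3H)-one
Product: 9 (1S,4R,4aR)-4-methyl-7-methylidene-1-(propan-2-yl)-1,2,3,4,4a,5,6,7-octahydronaphthalene
Conditions: Ph3PCH3Br, KOtBu (no excess over the salt), THF, 0 °C to rt
Reagents that add atoms: methyltriphenylphosphonium bromide, C[P+](c1ccccc1)(c1ccccc1)c1ccccc1.[Br-]
Why: Wittig methylenation of the unhindered enone carbonyl gives the s-trans diene, and working cold without free base avoids γ-deprotonation, so the contra-thermodynamic axial isopropyl (C7) and axial methyl (C10) groups and C1 are kept.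

**Step 6**
Reactants: 10 phloroglucinol
Product: 12 2,4-diformylphloroglucinol, via bis-iminium salt 11 (not isolated)
Conditions: POCl3 (2.2 equiv), DMF (2.2 equiv), EtOAc, 0 °C to rt; then H2O
Reagents that add atoms: N,N-dimethylformamide, CN(C)C=O; water, O
Why: Double Vilsmeier–Haack formylation stops cleanly at two formyl groups because these hydrogen-bonded groups deactivate the last free ring position, and no stereocentre is involved.

**Step 7**
Reactants: 9 (1S,4R,4aR)-4-methyl-7-methylidene-1-(propan-2-yl)-1,2,3,4,4a,5,6,7-octahydronaphthalene; 12 2,4-diformylphloroglucinol; 13 benzaldehyde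
Product: 15 guajadial C, via ortho-quinone methide 14 (not isolated)
Conditions: N,N'-dimethylethylenediamine (10 mol %), (CF3)2CHOH, 40 °C; diastereomers separated by chromatography
Reagents that add atoms: benzaldehyde, O=Cc1ccccc1; 2,4-diformylphloroglucinol, O=Cc1c(O)cc(O)c(C=O)c1O
Why: In this domino Knoevenagel condensation and inverse-demand oxa-Diels–Alder reaction the s-trans-locked diene can react only as a 2π partner at its exocyclic C4=C15 bond with O going to the more substituted C4, the alkenyl group (C5=C6) sits endo under the E-configured heterodiene so phenyl ends cis to C5 (R benzylic centre), and the axial isopropyl group on C7 blocks the α face under the endo-oriented quinone methide so O adds to the β face (S spiro centre).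

**Compound list**
1 | (R)-citronellal, (3R)-3,7-dimethyloct-6-enal | CC(C)=CCC[C@@H](C)CC=O | starting material
2 | methyl vinyl ketone | C=CC(C)=O | starting material
3 | (2R,3R)-3,7-dimethyl-2-(3-oxobutyl)oct-6-enal | CC(C)=CCC[C@@H](C)[C@H](C=O)CCC(C)=O | intermediate
4 | (4R)-4-[(2R)-6-methylhept-5-en-2-yl]cyclohex-2-en-1-one | CC(C)=CCC[C@@H](C)[C@H]1CCC(=O)C=C1 | intermediate
5 | (4aR,5R,8R,8aR)-5-methyl-8-(prop-1-en-2-yl)octahydronaphthalen-2(1H)-one (cis-fused; H1, H6, H10 on one face, H7 on the other) | CC(=C)[C@@H]1CC[C@@H](C)[C@H]2CCC(=O)C[C@@H]12 | intermediate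
6 | (4aR,5R,8S,8aS)-5-methyl-8-(propan-2-yl)octahydronaphthalen-2(1H)-one | CC(C)[C@@H]1CC[C@@H](C)[C@H]2CCC(=O)C[C@@H]12 | intermediate
7 | trimethylsilyl enol ether of 6 with the C4=C5 double bond | CC(C)[C@@H]1CC[C@@H](C)[C@H]2CCC(O[Si](C)(C)C)=C[C@@H]12 | intermediate
8 | (4aR,5R,8S)-5-methyl-8-(propan-2-yl)-4,4a,5,6,7,8-hexahydronaphthalen-2(3H)-one | CC(C)[C@@H]1CC[C@@H](C)[C@H]2CCC(=O)C=C12 | intermediate
9 | (1S,4R,4aR)-4-methyl-7-methylidene-1-(propan-2-yl)-1,2,3,4,4a,5,6,7-octahydronaphthalene (a muurola-4(15),5-diene) | CC(C)[C@@H]1CC[C@@H](C)[C@H]2CCC(=C)C=C12 | intermediate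
10 | phloroglucinol | Oc1cc(O)cc(O)c1 | starting material
11 | bis(dimethyliminium) dichloride of 12 | C[N+](C)=Cc1c(O)cc(O)c(C=[N+](C)C)c1O.[Cl-].[Cl-] | intermediate
12 | 2,4-diformylphloroglucinol (2,4,6-trihydroxybenzene-1,3-dicarbaldehyde) | O=Cc1c(O)cc(O)c(C=O)c1O | intermediate
13 | benzaldehyde | O=Cc1ccccc1 | starting material
14 | (E)-benzylidene ortho-quinone methide of 12 | O=C1/C(=C/c2ccccc2)C(O)=C(C=O)C(O)=C1C=O | intermediate
15 | guajadial C | CC(C)[C@@H]1CC[C@@H](C)[C@H]2CC[C@@]3(C=C12)C[C@H](c1ccccc1)c1c(O)c(C=O)c(O)c(C=O)c1O3 | target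

**Step count**
Total step count: 7. Longest linear sequence: 6 (steps 1, 2, 3, 4, 5 and 7).

**Steps most likely to fail**

*Step 2.* The simple enone may be too weak an enophile. A stronger Lewis acid would divert the reaction into two 1,2-hydride shifts and give the C7 epimer.
- The fallback sets out from 4 and activates the enophile instead of the acid.
- I2/pyridine in CH2Cl2 (addition–elimination α-iodination) gives (4R)-2-iodo-4-[(2R)-6-methylhept-5-en-2-yl]cyclohex-2-en-1-one F1.
- The lowered LUMO of F1 lets ZnBr2 in CH2Cl2 at low temperature close ring A through the same chair. This gives the 5-iodo derivative of the ene product F2.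
- Zn dust in AcOH–Et2O removes the iodine, and the route is rejoined at 5.

*Step 4.* Enolisation may go toward C3. That gives the wrong enone, and over-oxidation would aromatise ring B.
- The fallback sets out from 4 and runs through F1 and F2 as above. It then uses the halogen as a regiochemical marker.
- Zn and Me3SiCl in THF turn F2 into the zinc enolate located at C4=C5. Silylation of this enolate gives the isopropenyl silyl enol ether F3.
- Pd(OAc)2/O2 in DMSO then gives the isopropenyl enone F4.
- RhCl(PPh3)3/H2 saturates only the isopropenyl group, and the route is rejoined at 8.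

*Step 7.* The diene may isomerise in the ionising protic medium, the quinone methide may oligomerise, or the facial and endo selectivity may be modest.
- The fallback sets out from 12 and 13 and separates quinone methide generation from the cycloaddition.
- Condensation with morpholine in EtOH gives the isolable Mannich base 2,4,6-trihydroxy-5-[morpholin-4-yl(phenyl)methyl]benzene-1,3-dicarbaldehyde F5.
- Heating F5 with 9 in toluene at 100 °C releases 14 slowly under neutral aprotic conditions, and the route is rejoined at 15.

**Further compounds**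
F1 | step 2 | (4R)-2-iodo-4-[(2R)-6-methylhept-5-en-2-yl]cyclohex-2-en-1-one | CC(C)=CCC[C@@H](C)[C@H]1CCC(=O)C(I)=C1
F2 | step 2 | 5-iodo derivative of 5 (1-iodo in naphthalenone numbering, epimer mixture at the C–I carbon) | CC(=C)[C@@H]1CC[C@@H](C)[C@H]2CCC(=O)C(I)[C@@H]12
F3 | step 4 | trimethylsilyl enol ether of 5 with the C4=C5 double bond | CC(=C)[C@@H]1CC[C@@H](C)[C@H]2CCC(O[Si](C)(C)C)=C[C@@H]12
F4 | step 4 | (4aR,5R,8S)-5-methyl-8-(prop-1-en-2-yl)-4,4a,5,6,7,8-hexahydronaphthalen-2(3H)-one | CC(=C)[C@@H]1CC[C@@H](C)[C@H]2CCC(=O)C=C12
F5 | step 7 | 2,4,6-trihydroxy-5-[morpholin-4-yl(phenyl)methyl]benzene-1,3-dicarbaldehyde (racemic) | O=Cc1c(O)c(C=O)c(O)c(C(c2ccccc2)N2CCOCC2)c1O
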